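The route rests on the α-amino ketone at the aza-quaternary carbon shared by the pyrrolidine, azepanone and cyclopentene rings: its bond to the ethyl-bearing cyclopentene CH and the neighbouring azepanone C=O are the retron of a 1,2-shift. The cyclopentene is therefore made by contracting a six-membered carbocycle. The precursor is an N-Boc dienamide (2-pyrroline fused to a cyclohexadiene–butenolide) with a tertiary carbinol beside the N-bearing sp2 carbon. Lewis acid triggers an aza-semipinacol shift that in one operation creates the quaternary stereocentre, the ketone, the tetrasubstituted cyclopentene C=C and the lactone α-stereocentre. The precursor is assembled from a desymmetrised p-quinol and a serine-derived cyclic sulfamidate.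

Key step: step 15

Remark: stereocentres that are formed as mixtures and are erased in a later step are left undefined in the SMILES; ring stereochemistry is described in words and fixed by the SMILES of the compound list.

Step 1
Reactants: 1 tert-butyl 2-(4-hydroxyphenyl)acetate
Product: 2 tert-butyl 2-(1-hydroxy-4-oxocyclohexa-2,5-dien-1-yl)acetate (prochiral p-quinol)
Conditions: PhI(OAc)2, MeCN/H2O, 0 °C
Reagents that add atoms: water, O
Why: Oxidative dearomatisation of the para-substituted phenol by the hypervalent iodine reagent, in which water adds to the phenoxenium ion at the substituted para carbon and gives the p-quinol without a stereocentre.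

Step 2
Reactants: 2 tert-butyl 2-(1-hydroxy-4-oxocyclohexa-2,5-dien-1-yl)acetate
Product: 4 tert-butyl 2-[6-ethyl-1,4-bis(trimethylsilyloxy)cyclohexa-2,4-dien-1-yl]acetate (ethyl cis to the 1-silyloxy group), via bis(ethylzinc) alkoxide enolate 3 (not isolated)
Conditions: Et2Zn (3 equiv), Cu(OTf)2 (3 mol %), chiral BINOL-derived N,N-bis(1-phenylethyl)phosphoramidite (6 mol %, enantiomer chosen for the required enone), toluene, −30 °C; then TMSOTf, −30 → 0 °C
Reagents that add atoms: diethylzinc, CC[Zn]CC; trimethylsilyl trifluoromethanesulfonate, C[Si](C)(C)OS(=O)(=O)C(F)(F)F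
Why: Copper-catalysed enantioselective conjugate addition that desymmetrises the 4,4-disubstituted cyclohexadienone: the chiral copper–phosphoramidite catalyst selects one of the two enantiotopic enones, the zinc alkoxide of the quinol directs ethyl to the face syn to oxygen (which fixes both new stereocentres, ethyl cis to O), and the regiodefined zinc enolate is trapped by silylation.

Step 3
Reactants: 4 tert-butyl 2-[6-ethyl-1,4-bis(trimethylsilyloxy)cyclohexa-2,4-dien-1-yl]acetate
Product: 6 tert-butyl 2-(6-ethyl-1,5-dihydroxy-4-oxocyclohex-2-en-1-yl)acetate (ethyl cis to the tertiary 1-OH, trans to the secondary 5-OH), via bis-silylated α-silyloxy enone 5 (not isolated)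
Conditions: mCPBA, NaHCO3, CH2Cl2, −20 °C; then citric acid, MeOH, 20 °C
Reagents that add atoms: mCPBA, OOC(=O)c1cccc(Cl)c1
Why: Rubottom oxidation, in which mCPBA epoxidises the electron-rich silyl enol ether double bond (not the enone) anti to the neighbouring ethyl group, silyl migration gives the α-silyloxy ketone and acidic methanolysis frees both hydroxyls, so that the new secondary OH is trans to ethyl.

Step 4
Reactants: 6 tert-butyl 2-(6-ethyl-1,5-dihydroxy-4-oxocyclohex-2-en-1-yl)acetate; 7 2-(diethoxyphosphoryl)propanoic acid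
Product: 8 the 5-O-[2-(diethoxyphosphoryl)propanoyl] ester of 6 (epimers at the phosphonate carbon)
Conditions: DCC, DMAP (cat.), CH2Cl2, 0 °C
Reagents that add atoms: none
Why: Steglich esterification acylates the unhindered secondary α-ketol hydroxyl selectively over the tertiary carbinol, and the phosphonate-bearing carbon becomes sp2 in step 5.

Step 5
Reactants: 8 the 5-O-[2-(diethoxyphosphoryl)propanoyl] ester of 6
Product: 9 tert-butyl 2-(7-ethyl-6-hydroxy-3-methyl-2-oxo-2,6,7,7a-tetrahydro-1-benzofuran-6-yl)acetate (7-ethyl cis to 6-OH, trans to the ring oxygen at C7a)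
Conditions: LiCl, i-Pr2NEt, MeCN, 20 °C
Reagents that add atoms: none
Why: Intramolecular Horner–Wadsworth–Emmons olefination of the adjacent enone carbonyl under mild conditions closes the α-methylbutenolide (five-membered ring) and leaves the three stereocentres untouched.

Step 6
Reactants: 9 tert-butyl 2-(7-ethyl-6-hydroxy-3-methyl-2-oxo-2,6,7,7a-tetrahydro-1-benzofuran-6-yl)acetate
Product: 10 the 4,5-epoxide of 9 (epoxide oxygen syn to the 6-OH)
Conditions: VO(acac)2 (5 mol %), t-BuOOH, CH2Cl2, 0 → 20 °C
Reagents that add atoms: tert-butyl hydroperoxide, CC(C)(C)OO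
Why: Hydroxyl-directed vanadium-catalysed epoxidation of the allylic tertiary alcohol touches only the ring double bond next to the carbinol and delivers oxygen syn to OH (a configuration that is erased in step 7).

Step 7
Reactants: 10 the 4,5-epoxide of 9
Product: 11 tert-butyl 2-(7-ethyl-6-hydroxy-3-methyl-2,5-dioxo-2,4,5,6,7,7a-hexahydro-1-benzofuran-6-yl)acetate (vinylogous β-keto lactone)
Conditions: Pd(PPh3)4 (5 mol %), THF, 50 °C
Reagents that add atoms: none
Why: Isomerisation of a diene monoepoxide by zerovalent palladium, in which ionisation at the allylic C–O bond gives a π-allyl alkoxide and β-hydride elimination from the alkoxide carbon followed by reductive elimination gives the β,γ-unsaturated ketone with the butenolide conjugation retained.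

Step 8
Reactants: 12 (S)-3-(tert-butoxycarbonyl)-2,2-dimethyl-1,3-oxazolidine-4-carboxylic acid
Product: 13 S-ethyl (S)-3-(tert-butoxycarbonyl)-2,2-dimethyl-1,3-oxazolidine-4-carbothioate
Conditions: EtSH, DCC, DMAP (cat.), CH2Cl2, 0 °C
Reagents that add atoms: ethanethiol, CCS
Why: Steglich thioesterification at low temperature converts the serine-derived acid into the thioester without racemisation of the α-stereocentre.

Step 9
Reactants: 13 S-ethyl (S)-3-(tert-butoxycarbonyl)-2,2-dimethyl-1,3-oxazolidine-4-carbothioate; 14 methyl (R)-3-bromo-2-methylpropanoate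
Product: 16 tert-butyl (S)-4-[(S)-4-methoxy-3-methyl-4-oxobutanoyl]-2,2-dimethyl-1,3-oxazolidine-3-carboxylate, via alkylzinc bromide 15 (not isolated)
Conditions: 14, Zn, I2 (5 mol %), DMA, 70 °C; then 13, PdCl2(PPh3)2 (5 mol %), toluene, 20 °C
Reagents that add atoms: none
Why: Fukuyama coupling, in which zinc insertion into the primary bromide gives a β-zincated ester whose stereocentre is not involved and palladium-catalysed acylation by the thioester stops at the ketone without epimerisation.

Step 10
Reactants: 16 tert-butyl (S)-4-[(S)-4-methoxy-3-methyl-4-oxobutanoyl]-2,2-dimethyl-1,3-oxazolidine-3-carboxylate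
Product: 18 tert-butyl (S)-2,2-dimethyl-4-[(2S,4S)-4-methyl-5-oxooxolan-2-yl]-1,3-oxazolidine-3-carboxylate, via γ-hydroxy ester 17 (not isolated)
Conditions: LiBH(s-Bu)3, THF, −78 → 0 °C; then AcOH
Reagents that add atoms: none
Why: Felkin–Anh reduction of the N,N-disubstituted α-amino ketone by the bulky borohydride (hydride anti to the C–N bond) gives the syn (threo) alkoxide, which lactonises onto the methyl ester on warming, and with the methyl stereocentre brought in by 14 the cis-2,4-disubstituted lactone results.

Step 11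
Reactants: 18 tert-butyl (S)-2,2-dimethyl-4-[(2S,4S)-4-methyl-5-oxooxolan-2-yl]-1,3-oxazolidine-3-carboxylate
Product: 19 tert-butyl N-[(1S)-2-hydroxy-1-[(2S,4S)-4-methyl-5-oxooxolan-2-yl]ethyl]carbamate
Conditions: p-TsOH·H2O (10 mol %), MeOH, 20 °C
Reagents that add atoms: none
Why: Acid-catalysed transacetalisation in methanol removes the N,O-isopropylidene group while the Boc group and the lactone stay intact.

Step 12
Reactants: 19 tert-butyl N-[(1S)-2-hydroxy-1-[(2S,4S)-4-methyl-5-oxooxolan-2-yl]ethyl]carbamate
Product: 21 tert-butyl (4S)-4-[(2S,4S)-4-methyl-5-oxooxolan-2-yl]-1,2,3-oxathiazolidine-3-carboxylate 2,2-dioxide (cyclic sulfamidate), via cyclic sulfamidite 20 (not isolated)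
Conditions: SOCl2, pyridine, MeCN, −40 °C; then RuCl3 (1 mol %), NaIO4, MeCN/H2O, 0 °C
Reagents that add atoms: thionyl chloride, O=S(Cl)Cl; sodium periodate, [Na+].[O-]I(=O)(=O)=O
Why: Standard activation of an N-Boc 1,2-amino alcohol by cyclisation to the sulfamidite and ruthenium-catalysed oxidation to the cyclic sulfamidate, which does not touch the stereocentres.

Step 13
Reactants: 11 tert-butyl 2-(7-ethyl-6-hydroxy-3-methyl-2,5-dioxo-2,4,5,6,7,7a-hexahydro-1-benzofuran-6-yl)acetate; 21 the cyclic sulfamidate
Product: 23 tert-butyl 2-{4-[(2S)-2-(tert-butoxycarbonylamino)-2-[(2S,4S)-4-methyl-5-oxooxolan-2-yl]ethyl]-7-ethyl-6-hydroxy-3-methyl-2,5-dioxo-2,4,5,6,7,7a-hexahydro-1-benzofuran-6-yl}acetate (epimers at C4), via cesium N-sulfate 22 (not isolated)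
Conditions: Cs2CO3, DMF, 0 → 20 °C; then 1 M aq. HCl, EtOAc, 20 °C
Reagents that add atoms: none
Why: C-alkylation in which the carbanion stabilised by both the ketone and the butenolide opens the cyclic sulfamidate by SN2 attack at its CH2–O carbon and mild aqueous acid hydrolyses the N-sulfate, the new ring CH centre being a mixture that becomes sp2 in step 14.

Step 14
Reactants: 23 the keto carbamate
Product: 24 tricyclic N-Boc dienamide: the carbamate nitrogen is joined to the former ketone carbon of 23, which forms an enamide C=C with the former C4, so that an N-Boc 2-pyrroline (C5 S, bearing the (2S,4S)-4-methyl-5-oxooxolan-2-yl group) is fused to the cyclohexadiene–butenolide; ethyl, tertiary OH and CH2CO2t-Bu as in 11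
Conditions: PPTS (20 mol %), toluene, 4 Å molecular sieves, 70 °C
Reagents that add atoms: none
Why: Acid-catalysed intramolecular condensation of the carbamate N–H with the ring ketone (ene-carbamate formation, five-membered ring) is driven by removal of water and by conjugation of the new enamide with the butenolide.

Step 15
Reactants: 24 the tricyclic N-Boc dienamide
Product: 26 ring-contracted β-keto ester: N-Boc pyrrolidine fused to a cyclopentene, whose aza-quaternary fusion carbon carries the 3-tert-butoxy-3-oxopropanoyl group; cyclopentene C=C between the other fusion carbon and the lactone-bearing carbon; β,γ-unsaturated γ-lactone with α-methyl; ethyl trans to the lactone oxygen; pendant lactone unchanged, via lactone dienol 25 (not isolated)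
Conditions: BF3·OEt2 (30 mol %), CH2Cl2, −78 → −30 °C; pH 7 buffer
Reagents that add atoms: none
Why: Proposed new method: BF3 binds the butenolide carbonyl of the push–pull N-Boc dienamide, which makes the N-bearing sp2 carbon a vinylogous N-acyliminium centre; the ring bond from the adjacent tertiary carbinol carbon to the ethyl-bearing carbon then shifts suprafacially to that centre while the carbinol becomes the ketone, and the dienol(ate) that results is protonated at the lactone α-carbon by the proton released from the hydroxyl. The closest known reaction types are the acid- or halonium-triggered semipinacol rearrangement of α-hydroxy N-acyliminium ions generated from cyclic ene-carbamates, the α-iminol rearrangement and the humulone-to-isohumulone α-ketol ring contraction. No ring is closed by cyclisation: the six-membered carbocycle contracts to the cyclopentene through a three-centre 1,2-alkyl shift with retention at the migrating carbon. The aza-quaternary stereocentre is controlled by the ring-fusion CH–O stereocentre, because the planar fused butenolide holds the migrating carbon out of the dienamide plane on the face opposite to that hydrogen; the lactone α-stereocentre is set by kinetic α-protonation of the dienol from the convex face, cis to the CH–O hydrogen. The step needs migration of the ring carbon and not of the side chain, and α- and not γ-protonation: the CH2CO2t-Bu group is electron-poor and pseudo-equatorial and so should not migrate, and dienols are protonated kinetically at the α-carbon.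

Step 16
Reactants: 26 the ring-contracted β-keto ester; 27 1-bromo-3-chloropropane
Product: 28 the α-(3-chloropropyl) derivative of 26 (epimers at the new centre)
Conditions: K2CO3, DMF, 20 °C
Reagents that add atoms: none
Why: C-alkylation of the β-keto ester by the bromide end of the dihalide under carbonate conditions that do not deprotonate the lactone α-carbon, the new stereocentre being erased by the decarboxylation in step 17.

Step 17
Reactants: 28 the α-(3-chloropropyl) β-keto ester
Product: 31 CNP0315436.2 (target), via amino β-keto acid 29 (not isolated), via amino chloro ketone 30 (not isolated)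
Conditions: TFA, CH2Cl2, 0 → 35 °C; evaporate; then K2CO3, NaI (10 mol %), MeCN, 60 °C
Reagents that add atoms: none
Why: TFA cleaves the Boc carbamate and the tert-butyl ester, the β-keto acid decarboxylates, and after neutralisation the secondary amine closes the azepanone by iodide-catalysed 7-exo-tet N-alkylation without touching a stereocentre.

Compound list
1 | tert-butyl 2-(4-hydroxyphenyl)acetate | CC(C)(C)OC(=O)Cc1ccc(O)cc1 | starting material
2 | tert-butyl 2-(1-hydroxy-4-oxocyclohexa-2,5-dien-1-yl)acetate | CC(C)(C)OC(=O)CC1(O)C=CC(=O)C=C1 | intermediate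
3 | bis(ethylzinc) alkoxide enolate of the ethyl adduct | CC[C@H]1C=C(O[Zn]CC)C=C[C@@]1(CC(=O)OC(C)(C)C)O[Zn]CC | intermediate
4 | tert-butyl 2-[6-ethyl-1,4-bis(trimethylsilyloxy)cyclohexa-2,4-dien-1-yl]acetate, ethyl cis to 1-OSiMe3 | CC[C@H]1C=C(O[Si](C)(C)C)C=C[C@@]1(CC(=O)OC(C)(C)C)O[Si](C)(C)C | intermediate
5 | tert-butyl 2-[6-ethyl-4-oxo-1,5-bis(trimethylsilyloxy)cyclohex-2-en-1-yl]acetate | CC[C@H]1[C@H](O[Si](C)(C)C)C(=O)C=C[C@@]1(CC(=O)OC(C)(C)C)O[Si](C)(C)C | intermediate
6 | tert-butyl 2-(6-ethyl-1,5-dihydroxy-4-oxocyclohex-2-en-1-yl)acetate, ethyl cis to 1-OH and trans to 5-OH | CC[C@H]1[C@H](O)C(=O)C=C[C@]1(O)CC(=O)OC(C)(C)C | intermediate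
7 | 2-(diethoxyphosphoryl)propanoic acid | CCOP(=O)(OCC)C(C)C(=O)O | starting material
8 | 5-O-[2-(diethoxyphosphoryl)propanoyl] ester of 6 | CC[C@H]1[C@H](OC(=O)C(C)P(=O)(OCC)OCC)C(=O)C=C[C@]1(O)CC(=O)OC(C)(C)C | intermediate
9 | tert-butyl 2-(7-ethyl-6-hydroxy-3-methyl-2-oxo-2,6,7,7a-tetrahydro-1-benzofuran-6-yl)acetate | CC[C@H]1[C@@H]2OC(=O)C(C)=C2C=C[C@]1(O)CC(=O)OC(C)(C)C | intermediate
10 | 4,5-epoxide of 9, oxygen syn to 6-OH | CC[C@H]1[C@@H]2OC(=O)C(C)=C2[C@H]3O[C@H]3[C@]1(O)CC(=O)OC(C)(C)C | intermediate
11 | tert-butyl 2-(7-ethyl-6-hydroxy-3-methyl-2,5-dioxo-2,4,5,6,7,7a-hexahydro-1-benzofuran-6-yl)acetate | CC[C@H]1[C@@H]2OC(=O)C(C)=C2CC(=O)[C@]1(O)CC(=O)OC(C)(C)C | intermediate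
12 | (S)-3-(tert-butoxycarbonyl)-2,2-dimethyl-1,3-oxazolidine-4-carboxylic acid | CC(C)(C)OC(=O)N1C(C)(C)OC[C@H]1C(=O)O | starting material
13 | S-ethyl (S)-3-(tert-butoxycarbonyl)-2,2-dimethyl-1,3-oxazolidine-4-carbothioate | CCSC(=O)[C@@H]1COC(C)(C)N1C(=O)OC(C)(C)C | intermediate
14 | methyl (R)-3-bromo-2-methylpropanoate | COC(=O)[C@@H](C)CBr | starting material
15 | [(R)-3-methoxy-2-methyl-3-oxopropyl]zinc bromide | COC(=O)[C@@H](C)C[Zn]Br | intermediate
16 | tert-butyl (S)-4-[(S)-4-methoxy-3-methyl-4-oxobutanoyl]-2,2-dimethyl-1,3-oxazolidine-3-carboxylate | COC(=O)[C@@H](C)CC(=O)[C@@H]1COC(C)(C)N1C(=O)OC(C)(C)C | intermediate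
17 | tert-butyl (S)-4-[(1S,3S)-1-hydroxy-4-methoxy-3-methyl-4-oxobutyl]-2,2-dimethyl-1,3-oxazolidine-3-carboxylate | COC(=O)[C@@H](C)C[C@H](O)[C@@H]1COC(C)(C)N1C(=O)OC(C)(C)C | intermediate
18 | tert-butyl (S)-2,2-dimethyl-4-[(2S,4S)-4-methyl-5-oxooxolan-2-yl]-1,3-oxazolidine-3-carboxylate | C[C@H]1C[C@H](OC1=O)[C@@H]2COC(C)(C)N2C(=O)OC(C)(C)C | intermediate
19 | tert-butyl N-[(1S)-2-hydroxy-1-[(2S,4S)-4-methyl-5-oxooxolan-2-yl]ethyl]carbamate | C[C@H]1C[C@H](OC1=O)[C@H](CO)NC(=O)OC(C)(C)C | intermediate
20 | tert-butyl (4S)-4-[(2S,4S)-4-methyl-5-oxooxolan-2-yl]-1,2,3-oxathiazolidine-3-carboxylate 2-oxide | C[C@H]1C[C@H](OC1=O)[C@@H]2COS(=O)N2C(=O)OC(C)(C)C | intermediate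
21 | tert-butyl (4S)-4-[(2S,4S)-4-methyl-5-oxooxolan-2-yl]-1,2,3-oxathiazolidine-3-carboxylate 2,2-dioxide | C[C@H]1C[C@H](OC1=O)[C@@H]2COS(=O)(=O)N2C(=O)OC(C)(C)C | intermediate
22 | cesium N-sulfate of keto carbamate 23 | CC[C@H]1[C@@H]2OC(=O)C(C)=C2C(C[C@H](N(C(=O)OC(C)(C)C)S(=O)(=O)[O-])[C@@H]3C[C@H](C)C(=O)O3)C(=O)[C@]1(O)CC(=O)OC(C)(C)C.[Cs+] | intermediate
23 | tert-butyl 2-{4-[(2S)-2-(tert-butoxycarbonylamino)-2-[(2S,4S)-4-methyl-5-oxooxolan-2-yl]ethyl]-7-ethyl-6-hydroxy-3-methyl-2,5-dioxo-2,4,5,6,7,7a-hexahydro-1-benzofuran-6-yl}acetate | CC[C@H]1[C@@H]2OC(=O)C(C)=C2C(C[C@H](NC(=O)OC(C)(C)C)[C@@H]3C[C@H](C)C(=O)O3)C(=O)[C@]1(O)CC(=O)OC(C)(C)C | intermediate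
24 | tricyclic N-Boc dienamide (2-pyrroline fused to the cyclohexadiene–butenolide, tertiary carbinol beside the N-bearing carbon) | CC[C@H]1[C@@H]2OC(=O)C(C)=C2C3=C(N([C@@H](C3)[C@@H]4C[C@H](C)C(=O)O4)C(=O)OC(C)(C)C)[C@]1(O)CC(=O)OC(C)(C)C | intermediate
25 | lactone dienol of 26 | CC[C@H]1[C@@H]2OC(O)=C(C)C2=C2C[C@@H]([C@@H]3C[C@H](C)C(=O)O3)N(C(=O)OC(C)(C)C)[C@]12C(=O)CC(=O)OC(C)(C)C | intermediate
26 | ring-contracted N-Boc β-keto tert-butyl ester (cyclopentene fused to pyrrolidine and β,γ-unsaturated lactone) | CC[C@H]1[C@@H]2OC(=O)[C@H](C)C2=C2C[C@@H]([C@@H]3C[C@H](C)C(=O)O3)N(C(=O)OC(C)(C)C)[C@]12C(=O)CC(=O)OC(C)(C)C | intermediate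
27 | 1-bromo-3-chloropropane | ClCCCBr | starting material
28 | α-(3-chloropropyl) derivative of 26 | CC[C@H]1[C@@H]2OC(=O)[C@H](C)C2=C2C[C@@H]([C@@H]3C[C@H](C)C(=O)O3)N(C(=O)OC(C)(C)C)[C@]12C(=O)C(CCCCl)C(=O)OC(C)(C)C | intermediate
29 | amino β-keto acid from 28 | CC[C@H]1[C@@H]2OC(=O)[C@H](C)C2=C2C[C@@H]([C@@H]3C[C@H](C)C(=O)O3)N[C@]12C(=O)C(CCCCl)C(=O)O | intermediate
30 | amino 5-chloropentanoyl ketone | CC[C@H]1[C@@H]2OC(=O)[C@H](C)C2=C2C[C@@H]([C@@H]3C[C@H](C)C(=O)O3)N[C@]12C(=O)CCCCCl | intermediate
31 | CNP0315436.2 | CC[C@H]1[C@@H]2OC(=O)[C@H](C)C2=C2C[C@@H]([C@@H]3C[C@H](C)C(=O)O3)N3CCCCC(=O)[C@]213 | target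

Total step count: 17. Longest linear sequence: 12 steps (1 to 31 through steps 1–7 and 13–17).

Steps most likely to fail

Step 15. The cationic intermediate may lose water from the tertiary carbinol and aromatise to the benzofuranone, the ring bond may migrate too slowly because it is only partly aligned with the π system, or protonation may occur at the γ-carbon and give the conjugated butenolide. The fallback uses known chemistry and sets out from 24: NBS in CH2Cl2 at −78 °C brominates the dienamide terminus irreversibly and triggers the same 1,2-shift (the bromonium-promoted semipinacol rearrangement of hydroxy ene-carbamates), giving the α-bromo β,γ-unsaturated lactone F1. Zn dust in AcOH/THF at 0 °C then removes bromine through the zinc dienolate, whose α-protonation gives 26, where the route is rejoined.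

Step 2. The catalyst may discriminate the two enantiotopic enones poorly, the ethyl group may add anti to oxygen, or the zinc aldolate of the quinol may fragment by retro-aldol cleavage. The fallback sets out from 2: rhodium-catalysed asymmetric conjugate addition of potassium vinyltrifluoroborate ([RhCl(cod)]2, (R)-BINAP, Et3N, dioxane/H2O, 60 °C) desymmetrises the dienone and gives the vinyl enone F2. Hydrogenation of the terminal vinyl group only (H2, RhCl(PPh3)3, benzene) gives the ethyl enone F3, and TMSOTf/Et3N in CH2Cl2 at 0 °C silylates the hydroxyl and the only enolisable ketone position to give 4, where the route is rejoined.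

Step 7. The π-allyl alkoxide may eliminate toward a dienol that aromatises, or the epoxy alcohol may rearrange by a pinacol-type shift instead of the hydride shift. The fallback sets out from 10: SmI2 in THF/MeOH at −78 °C opens the γ,δ-epoxy-α,β-unsaturated lactone reductively to the δ-hydroxy β,γ-unsaturated lactone F4. Dess–Martin periodinane oxidises the secondary alcohol only and gives the enone F5, a tautomer of 11 that forms the same extended enolate; under the conditions of step 13 with 21 it gives 22, where the route is rejoined.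

Further compounds
F1 | step 15 | α-bromo derivative of 26 (bromine at the lactone α-carbon, epimers) | CC[C@H]1[C@@H]2OC(=O)C(C)(Br)C2=C2C[C@@H]([C@@H]3C[C@H](C)C(=O)O3)N(C(=O)OC(C)(C)C)[C@]12C(=O)CC(=O)OC(C)(C)C
F2 | step 2 | tert-butyl 2-(6-ethenyl-1-hydroxy-4-oxocyclohex-2-en-1-yl)acetate, ethenyl cis to OH | C=C[C@H]1CC(=O)C=C[C@]1(O)CC(=O)OC(C)(C)C
F3 | step 2 | tert-butyl 2-(6-ethyl-1-hydroxy-4-oxocyclohex-2-en-1-yl)acetate, ethyl cis to OH | CC[C@H]1CC(=O)C=C[C@]1(O)CC(=O)OC(C)(C)C
F4 | step 7 | tert-butyl 2-(7-ethyl-5,6-dihydroxy-3-methyl-2-oxo-2,3,5,6,7,7a-hexahydro-1-benzofuran-6-yl)acetate (C3 epimers) | CC[C@H]1[C@@H]2OC(=O)C(C)C2=C[C@@H](O)[C@]1(O)CC(=O)OC(C)(C)C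
F5 | step 7 | tert-butyl 2-(7-ethyl-6-hydroxy-3-methyl-2,5-dioxo-2,3,5,6,7,7a-hexahydro-1-benzofuran-6-yl)acetate (C3 epimers) | CC[C@H]1[C@@H]2OC(=O)C(C)C2=CC(=O)[C@]1(O)CC(=O)OC(C)(C)C
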